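Read each flask at 50 h and watch one ratio: solvolysis product over target.

the same everywhere: gas 15 mM (held)

| run | substrate | first nucleophile | remark | time |
|---|---|---|---|---|
| grey | 25 mM | 50 mM | run made earlier |  |
| red | 17 mM | 50 mM | run made earlier |  |
| green | 38 mM | 50 mM | run made earlier |  |
| dusk | 25 mM | 50.0 mM | everything together at the start | 50 h |
| autumn | 25 mM | 50.0 mM (fed, over 30 h) | all else is in the flask from the start; the feed brings no volume worth counting | 50 h |
| winter | 25 mM (fed, over 30 h) | 50.0 mM | all else is in the flask from the start; the feed brings no volume worth counting | 50 h |

| run | time / h | solvolysis product / % | target / % |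
|---|---|---|---|
| grey | 1.50 | 0.7 | 4.5 |
| grey | 5.00 | 2.1 | 21.9 |
| grey | 8.00 | 5.0 | 33.3 |
| grey | 12.0 | 7.1 | 41.7 |
| grey | 20.0 | 8.1 | 46.3 |
| grey | 25.0 | 8.4 | 47.8 |
| grey | 30.0 | 7.3 | 47.9 |
| red | 1.50 | 0.7 | 4.1 |
| red | 5.00 | 2.1 | 20.9 |
| red | 8.00 | 4.6 | 30.7 |
| red | 12.0 | 5.8 | 37.8 |
| red | 20.0 | 6.7 | 42.8 |
| red | 25.0 | 6.6 | 43.4 |
| red | 30.0 | 7.2 | 44.5 |
| green | 1.50 | 0.3 | 3.9 |
| green | 5.00 | 3.8 | 22.0 |
| green | 8.00 | 5.4 | 34.8 |
| green | 12.0 | 7.8 | 44.3 |
| green | 20.0 | 9.9 | 51.3 |
| green | 25.0 | 8.8 | 51.5 |
| green | 30.0 | 9.1 | 52.6 |

(standard deviation of a reading: 0.5 percentage points)

* the flask that comes out highest in amount of solvolysis product, in percent of the substrate charged, or "all alike" when all lie within 1.5 percentage points (dusk / autumn / winter / all alike)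
* solvolysis product at the end, in percent of the substrate charged, dusk
* solvolysis product at the end, in percent of the substrate charged, autumn
* solvolysis product at the end, in percent of the substrate charged, winter

- the numbers in the tables scatter by 0.5 percentage points (one standard deviation)
- at the start none of the gas is in solution

Assume that both products come from one short-lived intermediate, the target by way of first nucleophile and the solvolysis product without it. Each bit of target then brings solvolysis product in the ratio s/b. Here b is the fraction of the first nucleophile charge in the flask, and s is the split number, a selectivity factor: the b at which the two form equally. In a batch flask b falls steadily as target forms, so the rate integrates in closed form. Solvolysis product equals s/r times the natural log of starting b over final b, where r is the substrate charge over the nucleophile charge.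

Take the last 3 grey rows. They average 7.93% solvolysis product and 47.3% target, and with r at 0.500 they give s = 0.147. Check it on green: the same s predicts 9.67%, and the rows average 9.27%.

For autumn, read the grey target column row by row, setting each gain against the feed delivered by then. The gain of 17 percentage points up to 5.00 h meets under 0.167 of the charge. The gain of 4.6 points up to 20.0 h meets under 0.667. Weighted over these rows, and ignoring what target uses up, b averages 0.210. So I expect a ratio of 0.700. If the two products keep grey's sum of 55.3%, autumn reaches 22.7%. Dusk repeats grey at 7.93%. Winter has its whole first nucleophile charge from the start, and if its target reaches grey's 47.3%, b falls to 0.764. So winter's ratio stays under 0.193, lower than autumn's, and I name autumn highest.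

The forecast says autumn, with 8.3% for dusk, 25% for autumn and 3% for winter, arguing that “nucleophile is scarce during the active window”; my autumn figure is lower.

The flasks give 8.01% for dusk, 18.0% for autumn and 4.16% for winter, so autumn is highest.

    substrate → intermediate (k = 0.130 /h)
    intermediate → solvolysis product (k = 0.0610 /h)
    second nucleophile → decomposed reagent (k = 0.00520 /h)
    second nucleophile + intermediate → other capture product (k = 210 /M/h)
    first nucleophile + intermediate → target (k = 8.40 /M/h)
    gas ⇌ second nucleophile, rate k6*(csat - [second nucleophile]) (kL = 0.0540 /h)
    2 second nucleophile → homo dimer (k = 0.160 /M/h)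

Autumn's ratio at the end is 0.658 against my 0.700, and its two products sum to 45.3%, less than the 55.3% read on grey that I assumed. Now take a neighbour flask, which is autumn with 120 mM of first nucleophile. Its larger charge shrinks s to 0.0612, and the same feed clock, again ignoring what target uses up, gives b of 0.210 of that charge, so the ratio should be 0.291. At the end the neighbour flask holds 12.8% solvolysis product against 41.9% target, a ratio of 0.305.

The earlier runs and the new flask stem from a simulated flask with constants of no real substance; scatter was added.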